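**Plan**
- Retrosynthesis: the three MOM ethers and the C4 ketone are unmasked last; ring C is cut at the O1–C8a aryl ether bond (back to an aryl triflate and a free secondary alcohol); the C3–C4 bond is then cut (aldol) into a ring A aldehyde triflate and a ring B methyl ketone.
- Enabling feature: O1 joins the C2 stereocentre to C8a, the ring A carbon that sits beside the C8 side chain. Making O1–C8a from a C8a triflate therefore decides which ring A oxygen becomes O1 (8- rather than 6-substitution) and never touches the C2–O bond.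
- Forward: the ring A aldehyde triflate (from 2,4,6-trihydroxybenzaldehyde; side chain by iodination, alkynylation, hydrogenation) and the ring B chromene methyl ketone (pyran ring built first, from 4-bromoresorcinol) are joined by aldol addition; ring C closes last.
- Stereochemistry: C2 is set as an (S)-carbinol by RuCl(p-cymene)[(S,S)-TsDPEN] transfer hydrogenation of the aryl ketone and is carried with retention through the C–O coupling.
- End game: fluoride, MnO2, dilute HCl.

Key step: step 15

Assumption: the carbon that becomes C4 carries a silyloxy group whose configuration is irrelevant because it is oxidised to the ketone later; the aldol adduct and its silyl ether are racemic, and the carbinol, the flavan and the flavan-4-ol are carried as mixtures of the two C4 epimers, each (S) at the carbon that becomes C2.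

**Route**

Step 1
Reactants: 1 2-methylbut-3-yn-2-ol
Product: 2 triethyl[(2-methylbut-3-yn-2-yl)oxy]silane
Conditions: TESCl, imidazole, DMAP (cat.), DMF, rt
Reagents that add atoms: chlorotriethylsilane (TESCl), CC[Si](Cl)(CC)CC
Why: Silyl ether formation on an unhindered propargylic tertiary alcohol, which caps the oxygen that could otherwise compete for C8a in the ring closure.

Step 2
Reactants: 3 2,4,6-trihydroxybenzaldehyde
Product: 4 2-hydroxy-4,6-bis(methoxymethoxy)benzaldehyde
Conditions: MOMCl (2.2 equiv), i-Pr2NEt, CH2Cl2, 0 °C to rt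
Reagents that add atoms: chloromethyl methyl ether (MOMCl), COCCl
Why: MOM ether formation stops at the bis-ether because the last hydroxyl is locked in a hydrogen bond to the formyl group and resists alkylation with an amine base.

Step 3
Reactants: 4 2-hydroxy-4,6-bis(methoxymethoxy)benzaldehyde
Product: 5 2-hydroxy-3-iodo-4,6-bis(methoxymethoxy)benzaldehyde
Conditions: NIS, DMF, 0 °C to rt, dark
Reagents that add atoms: N-iodosuccinimide (NIS), O=C1CCC(=O)N1I
Why: Electrophilic aromatic iodination should go ortho to the free chelated phenol at C3, which is less crowded than C5 between the two MOM ethers, as in the 3-halogenation of 2-hydroxy-4,6-dialkoxyaryl carbonyl compounds.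

Step 4
Reactants: 5 2-hydroxy-3-iodo-4,6-bis(methoxymethoxy)benzaldehyde
Product: 6 6-formyl-2-iodo-3,5-bis(methoxymethoxy)phenyl trifluoromethanesulfonate
Conditions: Tf2O, pyridine, CH2Cl2, −20 to 0 °C
Reagents that add atoms: trifluoromethanesulfonic anhydride (Tf2O), O=S(=O)(OS(=O)(=O)C(F)(F)F)C(F)(F)F
Why: O-Sulfonylation of the phenol turns the oxygen-bearing carbon beside the future side chain into the electrophilic C8a and protects the ortho oxygen from cyclising onto the alkyne in the next step.

Step 5
Reactants: 6 6-formyl-2-iodo-3,5-bis(methoxymethoxy)phenyl trifluoromethanesulfonate; 2 triethyl[(2-methylbut-3-yn-2-yl)oxy]silane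
Product: 7 6-formyl-3,5-bis(methoxymethoxy)-2-[3-methyl-3-(triethylsilyloxy)but-1-yn-1-yl]phenyl trifluoromethanesulfonate
Conditions: PdCl2(PPh3)2 (cat.), CuI (cat.), Et3N, THF, rt
Reagents that add atoms: none
Why: Sonogashira coupling, in which oxidative addition into the C–I bond is far faster than into the C–OTf bond at room temperature, so only the iodide should react.

Step 6
Reactants: 7 6-formyl-3,5-bis(methoxymethoxy)-2-[3-methyl-3-(triethylsilyloxy)but-1-yn-1-yl]phenyl trifluoromethanesulfonate
Product: 8 6-formyl-3,5-bis(methoxymethoxy)-2-[3-methyl-3-(triethylsilyloxy)butyl]phenyl trifluoromethanesulfonate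
Conditions: H2 (1 atm), Pd/C (palladium on carbon), EtOAc, rt, stopped after two equivalents of H2
Reagents that add atoms: none
Why: Heterogeneous catalytic hydrogenation saturates the alkyne much faster than it attacks the electron-rich, doubly ortho-substituted aldehyde or the aryl triflate under neutral, base-free conditions.

Step 7
Reactants: 9 4-bromoresorcinol; 10 3-methylbut-2-enoic acid
Product: 12 6-bromo-7-hydroxy-2,2-dimethylchroman-4-one, via aryl enone 11 (not isolated)
Conditions: P2O5 in MeSO3H, 70 °C
Reagents that add atoms: none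
Why: Friedel–Crafts acylation at the ring carbon para to one hydroxyl (not the carbon between the hydroxyls) followed by oxa-Michael closure of the ortho hydroxyl, the standard chromanone synthesis from resorcinols, with the bromine fixing the linear 6,7-substitution.

Step 8
Reactants: 12 6-bromo-7-hydroxy-2,2-dimethylchroman-4-one
Product: 13 6-bromo-7-(methoxymethoxy)-2,2-dimethylchroman-4-one
Conditions: MOMCl, i-Pr2NEt, CH2Cl2, 0 °C to rt
Reagents that add atoms: chloromethyl methyl ether (MOMCl), COCCl
Why: MOM ether formation on the acidic phenol para to the ketone, which also removes the phenoxide that would slow the hydride reduction.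

Step 9
Reactants: 13 6-bromo-7-(methoxymethoxy)-2,2-dimethylchroman-4-one
Product: 14 racemic 6-bromo-7-(methoxymethoxy)-2,2-dimethylchroman-4-ol
Conditions: NaBH4, MeOH, 0 °C
Reagents that add atoms: none
Why: Borohydride reduction of the aryl ketone; the new carbinol centre is formed racemic and is removed in the next step.

Step 10
Reactants: 14 racemic 6-bromo-7-(methoxymethoxy)-2,2-dimethylchroman-4-ol
Product: 16 6-bromo-7-(methoxymethoxy)-2,2-dimethyl-2H-chromene, via benzylic mesylate 15 (not isolated)
Conditions: MsCl, Et3N, CH2Cl2, 0 °C to reflux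
Reagents that add atoms: none
Why: Mesylation and elimination under basic conditions, where the benzylic mesylate activated by the ortho and para ring oxygens eliminates readily to the conjugated chromene while the MOM ether is spared from acid.

Step 11
Reactants: 16 6-bromo-7-(methoxymethoxy)-2,2-dimethyl-2H-chromene
Product: 18 1-[7-(methoxymethoxy)-2,2-dimethyl-2H-chromen-6-yl]ethan-1-one, via aryllithium 17 (not isolated)
Conditions: n-BuLi, THF, −78 °C; MeC(O)N(OMe)Me; then AcOH
Reagents that add atoms: N-methoxy-N-methylacetamide, CON(C)C(C)=O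
Why: Bromine–lithium exchange gives an aryllithium stabilised by the ortho MOM oxygen, and Weinreb amide acylation stops at the ketone because the chelated tetrahedral adduct survives until the quench.

Step 12
Reactants: 18 1-[7-(methoxymethoxy)-2,2-dimethyl-2H-chromen-6-yl]ethan-1-one; 8 6-formyl-3,5-bis(methoxymethoxy)-2-[3-methyl-3-(triethylsilyloxy)butyl]phenyl trifluoromethanesulfonate
Product: 20 racemic 6-{1-hydroxy-3-[7-(methoxymethoxy)-2,2-dimethyl-2H-chromen-6-yl]-3-oxopropyl}-3,5-bis(methoxymethoxy)-2-[3-methyl-3-(triethylsilyloxy)butyl]phenyl trifluoromethanesulfonate, via lithium enolate 19 (not isolated)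
Conditions: LiN(SiMe3)2, THF, −78 °C; then 8; AcOH quench at −78 °C
Reagents that add atoms: none
Why: Lithium enolate aldol addition of the methyl ketone to the non-enolisable aldehyde forms the C3–C4 bond, and the cold acidic quench should suppress retro-aldol and dehydration; the new carbinol centre needs no control.

Step 13
Reactants: 20 racemic aldol adduct
Product: 21 racemic 6-{1-[(tert-butyldimethylsilyl)oxy]-3-[7-(methoxymethoxy)-2,2-dimethyl-2H-chromen-6-yl]-3-oxopropyl}-3,5-bis(methoxymethoxy)-2-[3-methyl-3-(triethylsilyloxy)butyl]phenyl trifluoromethanesulfonate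
Conditions: TBSOTf, 2,6-lutidine, CH2Cl2, −78 °C
Reagents that add atoms: tert-butyldimethylsilyl trifluoromethanesulfonate (TBSOTf), CC(C)(C)[Si](C)(C)OS(=O)(=O)C(F)(F)F
Why: Silylation of the hindered benzylic hydroxyl with a silyl triflate at low temperature blocks retro-aldol cleavage and masks the C4 oxygen for the reduction and the ring closure, while the aryl MOM ethers should survive the cold, buffered conditions.

Step 14
Reactants: 21 racemic silyloxy ketone
Product: 22 6-{(3S)-1-[(tert-butyldimethylsilyl)oxy]-3-hydroxy-3-[7-(methoxymethoxy)-2,2-dimethyl-2H-chromen-6-yl]propyl}-3,5-bis(methoxymethoxy)-2-[3-methyl-3-(triethylsilyloxy)butyl]phenyl trifluoromethanesulfonate (both epimers at the silyloxy carbon)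
Conditions: RuCl(p-cymene)[(S,S)-TsDPEN] (cat.), HCO2H/Et3N (5:2), EtOAc, 30 °C
Reagents that add atoms: none
Why: Noyori asymmetric transfer hydrogenation of an aryl alkyl ketone, in which the (S,S)-catalyst delivers hydride to the face that gives the (S)-carbinol (the sense seen with acetophenone, the chromenyl ring taking the place of phenyl), under catalyst control that the remote racemic silyloxy centre should not override.

Step 15
Reactants: 22 (3S)-carbinol aryl triflate
Product: 23 (2S)-4-[(tert-butyldimethylsilyl)oxy]-5,7-bis(methoxymethoxy)-2-[7-(methoxymethoxy)-2,2-dimethyl-2H-chromen-6-yl]-8-[3-methyl-3-(triethylsilyloxy)butyl]chromane (both C4 epimers)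
Conditions: Pd(OAc)2 (cat.), 2-(di-tert-butylphosphino)-2',4',6'-triisopropylbiphenyl (cat.), K3PO4, toluene, 80 °C
Reagents that add atoms: none
Why: Zerovalent palladium formed from Pd(OAc)2 and the bulky biaryl di-tert-butylphosphine inserts into the C8a–OTf bond, the alkoxide generated with K3PO4 replaces triflate on the divalent arylpalladium to give a seven-membered oxapalladacycle, and C–O reductive elimination forms O1–C8a. The closest known reaction type is the palladium-catalysed intramolecular etherification of aryl halides and sulfonates by tethered secondary alcohols, which gives 2-substituted chromans without loss of enantiopurity. Ring C closes as a six-membered ring by this reductive elimination, formally an exo ipso substitution at the trigonal carbon C8a. No stereocentre is created: C2 keeps its (S) configuration because the C2–O bond is never broken, so the easily ionised electron-rich benzylic carbinol is never turned into a leaving group. The step needs chemoselectivity for reductive elimination over β-hydride loss, which the bulky ligand should provide, and site selectivity for the C2 oxygen, which the substrate secures because the tertiary oxygen carries TES and the C4 oxygen carries TBS, the latter also preventing a five-membered palladium alkoxide chelate that would shed hydride. The triflate sits on the oxygen-bearing carbon next to the side chain, which fixes the 8-substituted rather than the 6-substituted flavanone pattern.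

Step 16
Reactants: 23 protected (2S)-4-silyloxyflavan
Product: 24 (2S)-8-(3-hydroxy-3-methylbutyl)-5,7-bis(methoxymethoxy)-2-[7-(methoxymethoxy)-2,2-dimethyl-2H-chromen-6-yl]chroman-4-ol (both C4 epimers)
Conditions: Bu4NF, THF, rt
Reagents that add atoms: none
Why: Fluoride desilylation removes both the secondary TBS and the tertiary TES ether while the MOM ethers, the chromene and the C2 ether are inert to fluoride.

Step 17
Reactants: 24 (2S)-flavan-4-ol
Product: 25 (2S)-8-(3-hydroxy-3-methylbutyl)-5,7-bis(methoxymethoxy)-2-[7-(methoxymethoxy)-2,2-dimethyl-2H-chromen-6-yl]chroman-4-one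
Conditions: MnO2 (activated, excess), CH2Cl2, rt
Reagents that add atoms: none
Why: MnO2 oxidation of the electron-rich benzylic alcohol under neutral conditions converges both C4 epimers on one ketone, cannot oxidise the tertiary alcohol, and avoids the base that would open the flavanone and racemise C2.

Step 18
Reactants: 25 (2S)-tris-MOM flavanone
Product: 26 (2S)-5,7-dihydroxy-2-(7-hydroxy-2,2-dimethyl-2H-chromen-6-yl)-8-(3-hydroxy-3-methylbutyl)chroman-4-one (CNP0423488.1)
Conditions: HCl (1 M aq.), MeOH, 40 °C
Reagents that add atoms: none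
Why: Acid-catalysed acetal exchange cleaves the three aryl MOM ethers, and the dilute acid and low temperature are chosen to spare the chromene, the tertiary alcohol and the C2 configuration.

**Compound list**
1 | 2-methylbut-3-yn-2-ol | CC(C)(O)C#C | starting material
2 | triethyl[(2-methylbut-3-yn-2-yl)oxy]silane | CC[Si](CC)(CC)OC(C)(C)C#C | intermediate
3 | 2,4,6-trihydroxybenzaldehyde | O=Cc1c(O)cc(O)cc1O | starting material
4 | 2-hydroxy-4,6-bis(methoxymethoxy)benzaldehyde | O=Cc1c(O)cc(OCOC)cc1OCOC | intermediate
5 | 2-hydroxy-3-iodo-4,6-bis(methoxymethoxy)benzaldehyde | O=Cc1c(O)c(I)c(OCOC)cc1OCOC | intermediate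
6 | 6-formyl-2-iodo-3,5-bis(methoxymethoxy)phenyl trifluoromethanesulfonate | O=Cc1c(OS(=O)(=O)C(F)(F)F)c(I)c(OCOC)cc1OCOC | intermediate
7 | 6-formyl-3,5-bis(methoxymethoxy)-2-[3-methyl-3-(triethylsilyloxy)but-1-yn-1-yl]phenyl trifluoromethanesulfonate | O=Cc1c(OS(=O)(=O)C(F)(F)F)c(C#CC(C)(C)O[Si](CC)(CC)CC)c(OCOC)cc1OCOC | intermediate
8 | 6-formyl-3,5-bis(methoxymethoxy)-2-[3-methyl-3-(triethylsilyloxy)butyl]phenyl trifluoromethanesulfonate | O=Cc1c(OS(=O)(=O)C(F)(F)F)c(CCC(C)(C)O[Si](CC)(CC)CC)c(OCOC)cc1OCOC | intermediate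
9 | 4-bromoresorcinol | Oc1ccc(Br)c(O)c1 | starting material
10 | 3-methylbut-2-enoic acid | CC(C)=CC(=O)O | starting material
11 | 1-(5-bromo-2,4-dihydroxyphenyl)-3-methylbut-2-en-1-one (formed in the flask, not isolated) | CC(C)=CC(=O)c1cc(Br)c(O)cc1O | intermediate
12 | 6-bromo-7-hydroxy-2,2-dimethylchroman-4-one | CC1(C)CC(=O)c2cc(Br)c(O)cc2O1 | intermediate
13 | 6-bromo-7-(methoxymethoxy)-2,2-dimethylchroman-4-one | CC1(C)CC(=O)c2cc(Br)c(OCOC)cc2O1 | intermediate
14 | racemic 6-bromo-7-(methoxymethoxy)-2,2-dimethylchroman-4-ol | CC1(C)CC(O)c2cc(Br)c(OCOC)cc2O1 | intermediate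
15 | racemic 6-bromo-7-(methoxymethoxy)-2,2-dimethylchroman-4-yl methanesulfonate (formed in the flask, not isolated) | CC1(C)CC(OS(C)(=O)=O)c2cc(Br)c(OCOC)cc2O1 | intermediate
16 | 6-bromo-7-(methoxymethoxy)-2,2-dimethyl-2H-chromene | CC1(C)C=Cc2cc(Br)c(OCOC)cc2O1 | intermediate
17 | [7-(methoxymethoxy)-2,2-dimethyl-2H-chromen-6-yl]lithium (formed in the flask, not isolated) | [Li]c1cc2C=CC(C)(C)Oc2cc1OCOC | intermediate
18 | 1-[7-(methoxymethoxy)-2,2-dimethyl-2H-chromen-6-yl]ethan-1-one | CC(=O)c1cc2C=CC(C)(C)Oc2cc1OCOC | intermediate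
19 | lithium enolate of 18, lithium 1-[7-(methoxymethoxy)-2,2-dimethyl-2H-chromen-6-yl]ethen-1-olate (formed in the flask, not isolated) | [Li]OC(=C)c1cc2C=CC(C)(C)Oc2cc1OCOC | intermediate
20 | racemic 6-{1-hydroxy-3-[7-(methoxymethoxy)-2,2-dimethyl-2H-chromen-6-yl]-3-oxopropyl}-3,5-bis(methoxymethoxy)-2-[3-methyl-3-(triethylsilyloxy)butyl]phenyl trifluoromethanesulfonate | CC[Si](CC)(CC)OC(C)(C)CCc1c(OCOC)cc(OCOC)c(C(O)CC(=O)c2cc3C=CC(C)(C)Oc3cc2OCOC)c1OS(=O)(=O)C(F)(F)F | intermediate
21 | racemic 6-{1-[(tert-butyldimethylsilyl)oxy]-3-[7-(methoxymethoxy)-2,2-dimethyl-2H-chromen-6-yl]-3-oxopropyl}-3,5-bis(methoxymethoxy)-2-[3-methyl-3-(triethylsilyloxy)butyl]phenyl trifluoromethanesulfonate | CC[Si](CC)(CC)OC(C)(C)CCc1c(OCOC)cc(OCOC)c(C(O[Si](C)(C)C(C)(C)C)CC(=O)c2cc3C=CC(C)(C)Oc3cc2OCOC)c1OS(=O)(=O)C(F)(F)F | intermediate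
22 | 6-{(3S)-1-[(tert-butyldimethylsilyl)oxy]-3-hydroxy-3-[7-(methoxymethoxy)-2,2-dimethyl-2H-chromen-6-yl]propyl}-3,5-bis(methoxymethoxy)-2-[3-methyl-3-(triethylsilyloxy)butyl]phenyl trifluoromethanesulfonate, both epimers at the silyloxy carbon | CC[Si](CC)(CC)OC(C)(C)CCc1c(OCOC)cc(OCOC)c(C(O[Si](C)(C)C(C)(C)C)C[C@H](O)c2cc3C=CC(C)(C)Oc3cc2OCOC)c1OS(=O)(=O)C(F)(F)F | intermediate
23 | (2S)-4-[(tert-butyldimethylsilyl)oxy]-5,7-bis(methoxymethoxy)-2-[7-(methoxymethoxy)-2,2-dimethyl-2H-chromen-6-yl]-8-[3-methyl-3-(triethylsilyloxy)butyl]chromane, both C4 epimers | CC[Si](CC)(CC)OC(C)(C)CCc1c(OCOC)cc(OCOC)c2c1O[C@H](c1cc3C=CC(C)(C)Oc3cc1OCOC)CC2O[Si](C)(C)C(C)(C)C | intermediate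
24 | (2S)-8-(3-hydroxy-3-methylbutyl)-5,7-bis(methoxymethoxy)-2-[7-(methoxymethoxy)-2,2-dimethyl-2H-chromen-6-yl]chroman-4-ol, both C4 epimers | CC(C)(O)CCc1c(OCOC)cc(OCOC)c2c1O[C@H](c1cc3C=CC(C)(C)Oc3cc1OCOC)CC2O | intermediate
25 | (2S)-8-(3-hydroxy-3-methylbutyl)-5,7-bis(methoxymethoxy)-2-[7-(methoxymethoxy)-2,2-dimethyl-2H-chromen-6-yl]chroman-4-one | CC(C)(O)CCc1c(OCOC)cc(OCOC)c2c1O[C@H](c1cc3C=CC(C)(C)Oc3cc1OCOC)CC2=O | intermediate
26 | (2S)-5,7-dihydroxy-2-(7-hydroxy-2,2-dimethyl-2H-chromen-6-yl)-8-(3-hydroxy-3-methylbutyl)chroman-4-one (CNP0423488.1) | CC(C)(O)CCc1c(O)cc(O)c2c1O[C@H](c1cc3c(cc1O)OC(C)(C)C=C3)CC2=O | target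

**Step count and risks**
Total steps: 18. Longest linear sequence: 12 steps (steps 2–6 and 12–18 from 3; equally steps 7–11 and 12–18 from 9).

Three steps most likely to fail:

1. Step 15 (ring closure). Oxidative addition at the doubly ortho-substituted triflate may be slow, base may cleave the S–O bond of the triflate, and β-hydride loss from the palladium alkoxide may oxidise the carbinol and reduce the arene. Fallback: close the same ring from the other side by Mitsunobu etherification with inversion. It sets out from 21, which is reduced with RuCl(p-cymene)[(R,R)-TsDPEN] and HCO2H/Et3N to the (3R)-carbinol aryl triflate F1. The triflate is cleaved with Et4NOH in aqueous dioxane to the (1R)-carbinol phenol F2. PPh3 and diisopropyl azodicarboxylate in THF at 0 °C then let the phenol displace the activated carbinol with inversion to form O1–C2, and the sequence comes back to the route at 23.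

2. Step 12 (aldol union). Addition of the bulky aryl ketone enolate to the doubly ortho-substituted aldehyde may be slow, the aldolate may revert or dehydrate, and the enolate may attack the triflate at sulfur. Fallback: reverse the order of bond formation around the ketone. It sets out from 8, which takes up the smaller lithium enolate of N-methoxy-N-methylacetamide (LiN(SiMe3)2, THF, −78 °C, AcOH quench) to give the β-hydroxy Weinreb amide F3. Silylation with TBSOTf and 2,6-lutidine gives the silyloxy Weinreb amide F4. Aryllithium 17, made from 16 as in step 11, is then added to F4 at −78 °C and the sequence comes back to the route at 21.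

3. Step 5 (side-chain alkynylation, with its hydrogenation in step 6). Discrimination between the crowded C–I bond and the C–OTf bond may be incomplete, and the following hydrogenation may over-reduce the aldehyde. Fallback: attach the saturated chain in one sp3–sp2 coupling. It sets out from 6. Separately, 2-methylbut-3-en-2-ol is silylated (TESCl, imidazole, DMAP, DMF) to triethyl[(2-methylbut-3-en-2-yl)oxy]silane F5, which is hydroborated with 9-borabicyclo[3.3.1]nonane in THF to the B-alkyl borane F6. A B-alkyl Suzuki–Miyaura coupling of F6 with the iodide of 6 (PdCl2(dppf), aqueous K3PO4, THF/DMF, rt to 50 °C) comes back to the route at 8.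

Further compounds
F1 | step 15 | 6-{(3R)-1-[(tert-butyldimethylsilyl)oxy]-3-hydroxy-3-[7-(methoxymethoxy)-2,2-dimethyl-2H-chromen-6-yl]propyl}-3,5-bis(methoxymethoxy)-2-[3-methyl-3-(triethylsilyloxy)butyl]phenyl trifluoromethanesulfonate, both epimers at the silyloxy carbon | CC[Si](CC)(CC)OC(C)(C)CCc1c(OCOC)cc(OCOC)c(C(O[Si](C)(C)C(C)(C)C)C[C@@H](O)c2cc3C=CC(C)(C)Oc3cc2OCOC)c1OS(=O)(=O)C(F)(F)F
F2 | step 15 | (1R)-3-[(tert-butyldimethylsilyl)oxy]-3-{2-hydroxy-4,6-bis(methoxymethoxy)-3-[3-methyl-3-(triethylsilyloxy)butyl]phenyl}-1-[7-(methoxymethoxy)-2,2-dimethyl-2H-chromen-6-yl]propan-1-ol, both epimers at the silyloxy carbon | CC[Si](CC)(CC)OC(C)(C)CCc1c(OCOC)cc(OCOC)c(C(O[Si](C)(C)C(C)(C)C)C[C@@H](O)c2cc3C=CC(C)(C)Oc3cc2OCOC)c1O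
F3 | step 12 | racemic 6-{1-hydroxy-3-[methoxy(methyl)amino]-3-oxopropyl}-3,5-bis(methoxymethoxy)-2-[3-methyl-3-(triethylsilyloxy)butyl]phenyl trifluoromethanesulfonate | CC[Si](CC)(CC)OC(C)(C)CCc1c(OCOC)cc(OCOC)c(C(O)CC(=O)N(C)OC)c1OS(=O)(=O)C(F)(F)F
F4 | step 12 | racemic 6-{1-[(tert-butyldimethylsilyl)oxy]-3-[methoxy(methyl)amino]-3-oxopropyl}-3,5-bis(methoxymethoxy)-2-[3-methyl-3-(triethylsilyloxy)butyl]phenyl trifluoromethanesulfonate | CC[Si](CC)(CC)OC(C)(C)CCc1c(OCOC)cc(OCOC)c(C(O[Si](C)(C)C(C)(C)C)CC(=O)N(C)OC)c1OS(=O)(=O)C(F)(F)F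
F5 | step 5 | triethyl[(2-methylbut-3-en-2-yl)oxy]silane | CC[Si](CC)(CC)OC(C)(C)C=C
F6 | step 5 | 9-[3-methyl-3-(triethylsilyloxy)butyl]-9-borabicyclo[3.3.1]nonane | CC[Si](CC)(CC)OC(C)(C)CCB1C2CCCC1CCC2
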